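## Structural features

The target, 8-(2,4-dihydroxy-6-pentylphenoxy)-6-hydroxy-3-pentyl-1H-isochromen-1-one, is an isocoumarin. Ring A is the benzo ring (C4a, C5, C6, C7, C8, C8a) and ring C is the pyranone (C1, O2, C3, C4), with a pentyl group on C3 and a hydroxyl on C6. An ether oxygen on C8 links ring A to C1' of a second benzene, ring B, which carries hydroxyls on C2' and C4' and a pentyl group on C6'. The target has no stereocentre; the only sp3 centres in the route are C1' and C6', adjacent and transient, formed in the annulation and erased on aromatization. The fragile groups are the enol lactone of ring C, which opens with hydroxide or alkoxide, and three free phenols on electron-rich rings that are easily oxidized or alkylated. The real difficulty is the diaryl ether: its oxygen is flanked by the C8a carbonyl carbon on ring A and by the C2' oxygen and the C6' pentyl group on ring B, so a direct aryl C–O coupling would be hindered on both sides. The key step exploits the fact that ring B is a 5-pentylresorcinol with the ether oxygen on C1' between C2' and C6'. Ring B is therefore the aromatized form of a cyclohexane-1,3-dione with carbonyls at C2' and C4', the ring A oxygen on C1' and the pentyl group on C6', so C1' can start as a malonate carbon that already carries that oxygen. One design point follows from this: the future C1 carboxyl on ring A sits ortho to the oxymalonate oxygen. As a methyl ester it would lie open to a 5-exo-trig Dieckmann attack by the malonate carbanion, the known route from salicylate oxymalonates to 3-hydroxybenzofuran-2-carboxylates, so it is carried as a tert-butyl ester.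

## Logic of the disconnections

19 to 18: the three O–CH3 bonds on the C6, C2' and C4' oxygens are cut. The phenols must be masked through the strongly basic C-acylation, and methyl ethers survive every earlier step. The forward step needs a Lewis-acid demethylation that leaves the enol lactone and the aryl–O–aryl bond alone.

18 to 16: the O2–C3 bond of the enol lactone is cut, giving a ketone at C3 and a tert-butyl ester at C1. The lactone is the most base-sensitive part, so it is formed late and under acid. The forward step must cleave the tert-butyl ester and dehydrate the keto acid 17 without tert-butylating the electron-rich rings.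

16 to 14 + 15: the C3–C4 bond is cut. C4 is the benzylic methyl carbon ortho to the ester and can be made nucleophilic by lateral lithiation; C3 and the pentyl chain come from 15. The forward step needs selective benzylic deprotonation and a single acylation.

14 to 13: the two O–CH3 bonds on ring B are cut. This is trivial, but it removes acidic protons before the lithium amide step.

13 to 10: two hydrogens are added back across ring B, at C1' and C6', with tautomerization to the diketone, so the arene becomes a cyclohexane-1,3-dione. The forward dehydrogenation must avoid strong acid, which would remove the tert-butyl ester.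

10 to 8: a methoxycarbonyl group is put back on C1'. This second activating group makes C1' a malonate carbon. The forward dealkoxycarbonylation must take the methyl β-keto ester and spare the tert-butyl benzoate.

8 to 5 + 6: the C1'–C6' and C2'–C3' bonds are cut. The six-membered ring falls apart into an oxymalonate and a nine-carbon enone, and the hindered ether oxygen is already in place on an sp3 carbon. The forward step must join the oxygen-bearing carbon to the enone β-carbon and close the ring from the methyl ketone, with no attack on the ring A ester.

5 to 3 + 4: the bond between the ether oxygen and C1' is cut. The difficult diaryl ether becomes a simple O-alkylation of a phenol with an activated bromide. The ring A ester must be inert to the carbanion of 5, which is why it is tert-butyl.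

3 to 2 to 1: the O–CH3 bond on the para oxygen and the O–C(CH3)3 bond of the ester are cut. The forward steps need selective esterification of the acid in the presence of two phenols, and selective methylation of the unchelated phenol.

## Other disconnections considered

Alternative 1: The cut runs through C4a–C4 and C8a–C1, so both carbon substituents of ring A are removed and ring A becomes an aryne between C4a and C8a. In the forward step, fluoride (CsF) would release the aryne from the silylaryl triflate A2, and the aryne would insert into a C–C bond of dimethyl malonate A3 to give the homophthalate A1.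
- In favour: one mild, neutral step would install both carbons at the right oxidation level. The C8 aryloxy group should steer the malonate carbon to C4a, the position distal to the oxygen, so the regiochemistry comes out as needed. Ring B stays aromatic throughout, so no decarboxylation or dehydrogenation is needed; on that point this plan is better than the chosen one.
- Against: the step closes no ring and leaves the main difficulty untouched. A2 must already contain the doubly ortho-substituted diaryl ether, made by coupling a hindered, electron-rich ring B phenol, and it needs an ortho silyl/triflate pair on a 1,2,3,5-tetrasubstituted arene.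
- Comparison: the chosen plan attaches the ether oxygen by O-alkylation in step 3 and builds ring B around it. From A1 to the isocoumarin, acylation at C4, ring closure and loss of the C4 carboxyl would take about as many steps as 14 to 19, so the endgames are equal. The overall sequence should be longer than ten steps.

Alternative 2: The cut is at O2–C3, with C1 tied back to the C2' oxygen, so the target is seen as the ring-opened form of the alkynyl depsidone A5. In the forward step, cationic monovalent gold (Ph3PAuCl with AgOTf) would activate the alkyne for 6-endo-dig attack by the depsidone carbonyl oxygen. Water would then add at C1, open the seven-membered lactone and free the C2' hydroxyl, giving A4.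
- In favour: the pyranone would form catalytically under neutral conditions with no strong base, directly in its final oxidation state. Only two methyl ethers would remain to be cleaved. In these respects the step is equal to or better than the endgame of the chosen plan, steps 8 to 10. The diaryl ether of A5 could be closed intramolecularly on an ester tether, which is easier than an intermolecular coupling.
- Against: 6-endo closure has to compete with 5-exo closure to an alkylidene phthalide for an alkyl-substituted alkyne, and water could hydrolyse the depsidone before cyclization. A5 also requires ring B as a finished 1,2,3,5-tetrasubstituted arene with differentiated oxygens, plus an alkynylation next to the carbonyl.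
- Comparison: the chosen plan makes ring B from an acyclic enone and 5 in step 4, whereas this plan moves all the ring B work into the precursor. The total should be longer than ten steps.

Alternative 3: Three bonds of ring B are cut (C2'–C3', C4'–C5' and C1'–C2'), leaving the diazoketone A7 and ethoxyacetylene A8. In the forward step, Wolff rearrangement of A7 would give an aryloxy vinylketene. A [2+2] addition with A8, four-electron ring opening, six-electron closure and tautomerization would then give the phenol A6.
- In favour: like the chosen plan, it builds ring B on an ether oxygen that is already in place, so the two are equal on the hindered C–O bond. It would deliver ring B aromatic in one step, which saves steps 5 and 6 and is better on that point. The regiochemistry is intrinsic to the pericyclic cascade.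
- Against: A7 is a β-aryloxy enone diazoketone whose preparation should take more, and more hazardous, steps than the two from 3 to 5. A donor-substituted vinylketene is a less proven partner. Photolysis limits scale, and the ethyl ether still needs the final Lewis-acid cleavage.
- Comparison: the step count is similar to the chosen route, at ten or eleven. The chosen plan uses ordinary enolate chemistry with inexpensive partners, at the price of two adjustment steps.

Key step: step 4

Remark on the chemistry: 6 and 15 are taken as purchasable, and 7 to 11 are carried as racemic diastereomer mixtures because C1' and C6' become sp2 in step 6.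

## Route

Step 1
Reactants: 1 orsellinic acid (2,4-dihydroxy-6-methylbenzoic acid)
Product: 2 tert-butyl 2,4-dihydroxy-6-methylbenzoate
Conditions: Cl3CC(=NH)Ot-Bu (2 equiv), THF–cyclohexane, rt
Reagents that add atoms: tert-butyl 2,2,2-trichloroacetimidate, CC(C)(C)OC(=N)C(Cl)(Cl)Cl
Why: Imidate esterification: the carboxylic acid protonates the trichloroacetimidate and the carboxylate takes up the tert-butyl group at room temperature, while the phenols, which need an added Lewis acid to react, should stay free and the electron-rich acid is not heated enough to decarboxylate.

Step 2
Reactants: 2 tert-butyl 2,4-dihydroxy-6-methylbenzoate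
Product: 3 tert-butyl 2-hydroxy-4-methoxy-6-methylbenzoate
Conditions: MeI (1.1 equiv), K2CO3, acetone, rt
Reagents that add atoms: iodomethane, CI
Why: Williamson methylation; the C2 hydroxyl is hydrogen-bonded to the ester carbonyl and is less acidic and less nucleophilic, so one equivalent of MeI should go to the para oxygen.

Step 3
Reactants: 3 tert-butyl 2-hydroxy-4-methoxy-6-methylbenzoate; 4 dimethyl bromomalonate
Product: 5 dimethyl 2-[2-(tert-butoxycarbonyl)-5-methoxy-3-methylphenoxy]malonate
Conditions: K2CO3, DMF, rt to 40 °C
Reagents that add atoms: none
Why: Williamson O-alkylation with an activated bromide; K2CO3 also deprotonates 5, but the hindered tert-butyl ester should resist the 5-exo-trig Dieckmann attack that an ortho methyl ester would suffer, so no benzofuranone should form.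

Step 4
Reactants: 5 dimethyl 2-[2-(tert-butoxycarbonyl)-5-methoxy-3-methylphenoxy]malonate; 6 (E)-non-3-en-2-one
Product: 8 tert-butyl 2-{[1-(methoxycarbonyl)-2,4-dioxo-6-pentylcyclohexyl]oxy}-4-methoxy-6-methylbenzoate (racemic diastereomer mixture), via Michael adduct 7 (not isolated)
Conditions: NaOMe (1.2 equiv), MeOH, rt then reflux; 1 M HCl, 0 °C
Reagents that add atoms: none
Why: Sodium methoxide deprotonates 5 at the malonate carbon (future C1'), and this tertiary carbanion adds to the β-carbon of 6 (future C6', which carries the pentyl group) to give the enolate of 7. Proton exchange in methanol gives the methyl-ketone enolate, whose carbon (future C3') attacks one of the geminal methyl esters (future C2') and expels methoxide, a 6-exo-trig Claisen closure of ring B. The product is deprotonated at C3' between the two carbonyls, and this stabilized enolate pulls the reversible Michael addition and the ring closure forward until the acid work-up. The closest known reaction is the Michael–Claisen annulation of dimethyl malonate with the same enone, the standard entry to 5-pentylcyclohexane-1,3-dione; the only change is the aryloxy group on the malonate carbon, which makes C1' quaternary in 8. C1' and C6' become stereocentres with no controlling element, so a racemic mixture of diastereomers is expected and accepted, because both centres become sp2 in step 6. The regiochemistry is fixed by the roles of the partners: the oxygen-bearing carbon is the only nucleophilic site of 5 and can only bond to the β-carbon, and only the methyl side of the ketone can close a six-membered ring. The step also needs chemoselectivity between the malonate esters and the ring A ester, and the tert-butyl ester is neither transesterified by methoxide nor acylated by the neighbouring carbanion.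

Step 5
Reactants: 8 tert-butyl 2-{[1-(methoxycarbonyl)-2,4-dioxo-6-pentylcyclohexyl]oxy}-4-methoxy-6-methylbenzoate
Product: 10 tert-butyl 2-[(2,4-dioxo-6-pentylcyclohexyl)oxy]-4-methoxy-6-methylbenzoate (racemic diastereomer mixture), via β-keto acid 9 (not isolated)
Conditions: LiCl (3 equiv), DMSO–H2O, 120 °C
Reagents that add atoms: none
Why: Krapcho dealkoxycarbonylation: chloride attacks the methyl group of the activated β-keto ester in an SN2 step and the carboxylate of 9 loses CO2; the tert-butyl benzoate cannot react by SN2, and the quaternary centre does not hinder attack at the remote methyl carbon.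

Step 6
Reactants: 10 tert-butyl 2-[(2,4-dioxo-6-pentylcyclohexyl)oxy]-4-methoxy-6-methylbenzoate
Product: 13 tert-butyl 2-(2,4-dihydroxy-6-pentylphenoxy)-4-methoxy-6-methylbenzoate, via bis(silyl) dienol ether 11 (not isolated), via bis(silyl) aryl ether 12 (not isolated)
Conditions: TMSOTf (2.4 equiv), Et3N, CH2Cl2, 0 °C; hexane, filtration; DDQ (1.1 equiv), 2,4,6-collidine, CH2Cl2, 0 °C to rt; K2CO3 (cat.), MeOH, rt
Reagents that add atoms: none
Why: Soft enolization turns the dione into a bis(silyloxy)cyclohexadiene (11 or its double-bond isomer, which converge), DDQ removes hydride from an allylic ring position and proton loss gives the arene, a known quinone dehydrogenation of silyl enol ethers; no strong acid is present, so the tert-butyl ester should survive, and carbonate in methanol removes the labile aryl silyl ethers.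

Step 7
Reactants: 13 tert-butyl 2-(2,4-dihydroxy-6-pentylphenoxy)-4-methoxy-6-methylbenzoate
Product: 14 tert-butyl 2-(2,4-dimethoxy-6-pentylphenoxy)-4-methoxy-6-methylbenzoate
Conditions: MeI (3 equiv), K2CO3, DMF, rt
Reagents that add atoms: iodomethane, CI
Why: Williamson ether synthesis on both ring B phenols, which removes the acidic protons before the lithium amide step.

Step 8
Reactants: 14 tert-butyl 2-(2,4-dimethoxy-6-pentylphenoxy)-4-methoxy-6-methylbenzoate; 15 N-methoxy-N-methylhexanamide
Product: 16 tert-butyl 2-(2,4-dimethoxy-6-pentylphenoxy)-4-methoxy-6-(2-oxoheptyl)benzoate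
Conditions: LiN(i-Pr)2 (1.2 equiv), THF, −78 °C; then 15, −78 to −20 °C; aq. NH4Cl
Reagents that add atoms: none
Why: Lateral lithiation of an ortho-toluate: lithium diisopropylamide removes a proton from the methyl group ortho to the ester, and the delocalized benzylic anion is acylated by the Weinreb amide; the chelated tetrahedral adduct lasts until the quench, so a single acyl group should be introduced, and the tert-butyl ester suppresses self-condensation.

Step 9
Reactants: 16 tert-butyl 2-(2,4-dimethoxy-6-pentylphenoxy)-4-methoxy-6-(2-oxoheptyl)benzoate
Product: 18 8-(2,4-dimethoxy-6-pentylphenoxy)-6-methoxy-3-pentyl-1H-isochromen-1-one, via keto acid 17 (not isolated)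
Conditions: CF3CO2H–CH2Cl2 (1:2), anisole, 0 °C to rt
Reagents that add atoms: none
Why: Acid removes the tert-butyl group as isobutene, and the keto acid 17 closes through its enol with loss of water to the conjugated isocoumarin, the usual enol lactonization of 2-(2-oxoalkyl)benzoic acids; anisole traps tert-butyl cations that could otherwise alkylate the electron-rich rings.

Step 10
Reactants: 18 8-(2,4-dimethoxy-6-pentylphenoxy)-6-methoxy-3-pentyl-1H-isochromen-1-one
Product: 19 8-(2,4-dihydroxy-6-pentylphenoxy)-6-hydroxy-3-pentyl-1H-isochromen-1-one
Conditions: BBr3 (8 equiv), CH2Cl2, −78 °C to rt; then MeOH, H2O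
Reagents that add atoms: none
Why: Lewis-acid ether cleavage: BBr3 binds each methoxy oxygen and bromide removes the methyl group by SN2; the aryl–O–aryl ether offers no sp3 carbon for attack, and the enol lactone should tolerate the reagent.

## Compound list

1 | orsellinic acid (2,4-dihydroxy-6-methylbenzoic acid) | Cc1cc(O)cc(O)c1C(=O)O | starting material
2 | tert-butyl 2,4-dihydroxy-6-methylbenzoate | Cc1cc(O)cc(O)c1C(=O)OC(C)(C)C | intermediate
3 | tert-butyl 2-hydroxy-4-methoxy-6-methylbenzoate | COc1cc(C)c(C(=O)OC(C)(C)C)c(O)c1 | intermediate
4 | dimethyl bromomalonate | COC(=O)C(Br)C(=O)OC | starting material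
5 | dimethyl 2-[2-(tert-butoxycarbonyl)-5-methoxy-3-methylphenoxy]malonate | COC(=O)C(Oc1cc(OC)cc(C)c1C(=O)OC(C)(C)C)C(=O)OC | intermediate
6 | (E)-non-3-en-2-one | CCCCC/C=C/C(C)=O | starting material
7 | dimethyl 2-[2-(tert-butoxycarbonyl)-5-methoxy-3-methylphenoxy]-2-(2-oxononan-4-yl)malonate (racemic, not isolated) | CCCCCC(CC(C)=O)C(Oc1cc(OC)cc(C)c1C(=O)OC(C)(C)C)(C(=O)OC)C(=O)OC | intermediate
8 | tert-butyl 2-{[1-(methoxycarbonyl)-2,4-dioxo-6-pentylcyclohexyl]oxy}-4-methoxy-6-methylbenzoate (racemic diastereomer mixture) | CCCCCC1CC(=O)CC(=O)C1(Oc1cc(OC)cc(C)c1C(=O)OC(C)(C)C)C(=O)OC | intermediate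
9 | 1-[2-(tert-butoxycarbonyl)-5-methoxy-3-methylphenoxy]-2,4-dioxo-6-pentylcyclohexane-1-carboxylic acid (racemic diastereomer mixture, present as its lithium salt, not isolated) | CCCCCC1CC(=O)CC(=O)C1(Oc1cc(OC)cc(C)c1C(=O)OC(C)(C)C)C(=O)O | intermediate
10 | tert-butyl 2-[(2,4-dioxo-6-pentylcyclohexyl)oxy]-4-methoxy-6-methylbenzoate (racemic diastereomer mixture) | CCCCCC1CC(=O)CC(=O)C1Oc1cc(OC)cc(C)c1C(=O)OC(C)(C)C | intermediate
11 | tert-butyl 4-methoxy-6-methyl-2-{[6-pentyl-2,4-bis(trimethylsilyloxy)cyclohexa-2,4-dien-1-yl]oxy}benzoate (racemic diastereomer mixture, not isolated) | CCCCCC1C=C(O[Si](C)(C)C)C=C(O[Si](C)(C)C)C1Oc1cc(OC)cc(C)c1C(=O)OC(C)(C)C | intermediate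
12 | tert-butyl 4-methoxy-6-methyl-2-[6-pentyl-2,4-bis(trimethylsilyloxy)phenoxy]benzoate (not isolated) | CCCCCc1cc(O[Si](C)(C)C)cc(O[Si](C)(C)C)c1Oc1cc(OC)cc(C)c1C(=O)OC(C)(C)C | intermediate
13 | tert-butyl 2-(2,4-dihydroxy-6-pentylphenoxy)-4-methoxy-6-methylbenzoate | CCCCCc1cc(O)cc(O)c1Oc1cc(OC)cc(C)c1C(=O)OC(C)(C)C | intermediate
14 | tert-butyl 2-(2,4-dimethoxy-6-pentylphenoxy)-4-methoxy-6-methylbenzoate | CCCCCc1cc(OC)cc(OC)c1Oc1cc(OC)cc(C)c1C(=O)OC(C)(C)C | intermediate
15 | N-methoxy-N-methylhexanamide | CCCCCC(=O)N(C)OC | starting material
16 | tert-butyl 2-(2,4-dimethoxy-6-pentylphenoxy)-4-methoxy-6-(2-oxoheptyl)benzoate | CCCCCC(=O)Cc1cc(OC)cc(Oc2c(OC)cc(OC)cc2CCCCC)c1C(=O)OC(C)(C)C | intermediate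
17 | 2-(2,4-dimethoxy-6-pentylphenoxy)-4-methoxy-6-(2-oxoheptyl)benzoic acid (not isolated) | CCCCCC(=O)Cc1cc(OC)cc(Oc2c(OC)cc(OC)cc2CCCCC)c1C(=O)O | intermediate
18 | 8-(2,4-dimethoxy-6-pentylphenoxy)-6-methoxy-3-pentyl-1H-isochromen-1-one | CCCCCc1cc2cc(OC)cc(Oc3c(OC)cc(OC)cc3CCCCC)c2c(=O)o1 | intermediate
19 | 8-(2,4-dihydroxy-6-pentylphenoxy)-6-hydroxy-3-pentyl-1H-isochromen-1-one | CCCCCc1cc2cc(O)cc(Oc3c(O)cc(O)cc3CCCCC)c2c(=O)o1 | target

## Step count and least certain steps

Total step count: 10. Longest linear sequence: 10 steps, from 1 to 19.

Step 4, the key step. The most likely failure is a slow and reversible conjugate addition of the hindered tertiary carbanion to the β-alkyl enone. The adduct could then revert to its components while the enone is used up by methoxide addition and self-condensation. The fallback sets out from 5 and replaces 6 by purchased non-3-yn-2-one under the same base. Addition to the ynone should be much less reversible, and Claisen closure through the cis enone would give tert-butyl 2-{[1-(methoxycarbonyl)-2,4-dioxo-6-pentylcyclohex-5-en-1-yl]oxy}-4-methoxy-6-methylbenzoate F1. Treatment of F1 with LiCl in wet DMSO would remove the methyl ester, and the ring would aromatize by tautomerization alone, with no oxidant. The fallback comes back to the route at 13 and replaces steps 4 to 6.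

Step 3. The most likely failure is bromine transfer from 4 to the chelated, slowly reacting phenoxide or to the anion of 5, together with base-induced self-condensation of 4. The fallback sets out from 3 and forms the same O–C bond by carbenoid O–H insertion: purchased dimethyl diazomalonate with Rh2(OAc)4 in toluene at 80 °C, under neutral conditions. It comes back at 5 and makes no new compound (F0).

Step 6. The most likely failure is incomplete silylation of the hindered C2' carbonyl or adduct formation with the quinone, so that dehydrogenation stalls; acid traces could also remove the tert-butyl group early. The fallback sets out from 10 and gives up the tert-butyl ester, which is no longer needed once no malonate carbanion remains in the molecule. Bromination and dehydrobromination with CuBr2 and LiBr in refluxing MeCN, followed by brief CF3CO2H treatment, would give 2-(2,4-dihydroxy-6-pentylphenoxy)-4-methoxy-6-methylbenzoic acid F2. Exhaustive methylation (MeI, K2CO3, DMF) would give methyl 2-(2,4-dimethoxy-6-pentylphenoxy)-4-methoxy-6-methylbenzoate F3. Lateral lithiation and acylation with 15, as in step 8, would give methyl 2-(2,4-dimethoxy-6-pentylphenoxy)-4-methoxy-6-(2-oxoheptyl)benzoate F4. Enol lactonization of F4 with TsOH in refluxing toluene brings the fallback back to the route at 18.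

Step 8. The most likely failure is proton transfer from the α-methylene of 15 to the benzylic anion, which would return 14, or incomplete lateral deprotonation. The fallback sets out from 14 and adds the same lithiated species to hexanal, a faster electrophile, to give racemic tert-butyl 2-(2,4-dimethoxy-6-pentylphenoxy)-6-(2-hydroxyheptyl)-4-methoxybenzoate F5. Oxidation of F5 with Dess–Martin periodinane comes back to the route at 16.

## Further compounds

F1 | step 4 | tert-butyl 2-{[1-(methoxycarbonyl)-2,4-dioxo-6-pentylcyclohex-5-en-1-yl]oxy}-4-methoxy-6-methylbenzoate (racemic) | CCCCCC1=CC(=O)CC(=O)C1(Oc1cc(OC)cc(C)c1C(=O)OC(C)(C)C)C(=O)OC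
F0 | step 3 | none | none
F2 | step 6 | 2-(2,4-dihydroxy-6-pentylphenoxy)-4-methoxy-6-methylbenzoic acid | CCCCCc1cc(O)cc(O)c1Oc1cc(OC)cc(C)c1C(=O)O
F3 | step 6 | methyl 2-(2,4-dimethoxy-6-pentylphenoxy)-4-methoxy-6-methylbenzoate | CCCCCc1cc(OC)cc(OC)c1Oc1cc(OC)cc(C)c1C(=O)OC
F4 | step 6 | methyl 2-(2,4-dimethoxy-6-pentylphenoxy)-4-methoxy-6-(2-oxoheptyl)benzoate | CCCCCC(=O)Cc1cc(OC)cc(Oc2c(OC)cc(OC)cc2CCCCC)c1C(=O)OC
F5 | step 8 | tert-butyl 2-(2,4-dimethoxy-6-pentylphenoxy)-6-(2-hydroxyheptyl)-4-methoxybenzoate (racemic) | CCCCCC(O)Cc1cc(OC)cc(Oc2c(OC)cc(OC)cc2CCCCC)c1C(=O)OC(C)(C)C
A1 | alternative 1 | methyl 2-(2,4-dimethoxy-6-pentylphenoxy)-4-methoxy-6-(2-methoxy-2-oxoethyl)benzoate | COC(=O)Cc1cc(OC)cc(Oc2c(OC)cc(OC)cc2CCCCC)c1C(=O)OC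
A2 | alternative 1 | 3-(2,4-dimethoxy-6-pentylphenoxy)-5-methoxy-2-(trimethylsilyl)phenyl trifluoromethanesulfonate | CCCCCc1cc(OC)cc(OC)c1Oc1cc(OC)cc(OS(=O)(=O)C(F)(F)F)c1[Si](C)(C)C
A3 | alternative 1 | dimethyl malonate | COC(=O)CC(=O)OC
A4 | alternative 2 | 8-(2-hydroxy-4-methoxy-6-pentylphenoxy)-6-methoxy-3-pentyl-1H-isochromen-1-one | CCCCCc1cc2cc(OC)cc(Oc3c(O)cc(OC)cc3CCCCC)c2c(=O)o1
A5 | alternative 2 | 1-(hept-1-yn-1-yl)-3,8-dimethoxy-6-pentyl-11H-dibenzo[b,e][1,4]dioxepin-11-one | CCCCCC#Cc1cc(OC)cc2Oc3c(CCCCC)cc(OC)cc3OC(=O)c12
A6 | alternative 3 | methyl 2-(4-ethoxy-2-hydroxy-6-pentylphenoxy)-4-methoxy-6-methylbenzoate | CCCCCc1cc(OCC)cc(O)c1Oc1cc(OC)cc(C)c1C(=O)OC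
A7 | alternative 3 | methyl 2-{[(1E)-4-diazo-3-oxo-2-pentylbut-1-en-1-yl]oxy}-4-methoxy-6-methylbenzoate | CCCCC/C(=C\Oc1cc(OC)cc(C)c1C(=O)OC)C(=O)C=[N+]=[N-]
A8 | alternative 3 | ethoxyacetylene | CCOC#C
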